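# Total synthesis proposal for CNP0198878.1 by Nozaki–Hiyama–Kishi closure of C7–C8

## Retrosynthetic overview

Cembrane numbering: C1 = CH bearing C15(=C17H2)–C16. C3 = CHOAc. C4 and C7 = tetrahydrofuran carbons. C8 = carbinol (C19 methyl). C11 = ketone. C12 = lactone O-carbon (C20 methyl).
Feature: the C7–C8 bond of the 14-membered carbocycle joins the oxygen-bearing CH of the tetrahydrofuran ring (O–C4–C5–C6–C7) to the methyl-bearing carbinol C8, and it lies across the ring from the seven-membered α-methylene lactone (C15–C16–O–C12–C13–C14–C1).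
Disconnections: lactone C16–O (last); C8–OH/C9–H (8,9-epoxide plus hydride); tetrahydrofuran O–C4 (C7 hydroxyl onto a 3,4-epoxide); C7–C8 (aldehyde plus E-2-iodoalkene, CrCl2/NiCl2).
The open chain comes from (R)-carvone (C1–C4 and C13–C18, by Eschenmoser–Tanabe fragmentation), a C3 ylide (C11, C12, C20), an allyl ether (C5–C7), a sulfonium methylide (C10) and propyne (C8, C9, C19).
Ring order: 14-membered carbocycle, then tetrahydrofuran, then seven-membered lactone.

Key step: step 22

Assumption: C11 is a transient stereocentre (a ketone in the target); the (11S) epimer expected from Felkin–Anh addition is drawn and carried, and the (11R) epimer would serve equally.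

## Route

Step 1
Reactants: 1 (R)-(−)-carvone
Product: 2 (R)-10-chlorocarvone [(5R)-5-(3-chloroprop-1-en-2-yl)-2-methylcyclohex-2-en-1-one]
Conditions: Ca(OCl)2, solid CO2, CH2Cl2/H2O, 0 °C
Reagents that add atoms: calcium hypochlorite, [Ca+2].[O-]Cl.[O-]Cl
Why: Ene-type allylic chlorination by HOCl made in situ attacks only the electron-rich isopropenyl alkene (the enone alkene is deactivated) and shifts the double bond to give the 2-(chloromethyl)allyl unit, which puts a leaving group on C16 without touching the C1 stereocentre.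

Step 2
Reactants: 2 (R)-10-chlorocarvone
Product: 3 (R)-10-acetoxycarvone
Conditions: KOAc, n-Bu4NI (cat.), DMF, 50 °C
Reagents that add atoms: potassium acetate, [K+].CC([O-])=O
Why: SN2 displacement of the primary allylic chloride by acetate, a weak base that should not trigger aromatisation of the cyclohexenone.

Step 3
Reactants: 3 (R)-10-acetoxycarvone
Product: 4 (1R,4R,6R)-4-(3-hydroxyprop-1-en-2-yl)-1-methyl-7-oxabicyclo[4.1.0]heptan-2-one
Conditions: 30% aq. H2O2, NaOH, MeOH, 0 °C
Reagents that add atoms: hydrogen peroxide, OO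
Why: Weitz–Scheffer nucleophilic epoxidation of the enone by hydroperoxide, anti to the side chain (both new centres are erased in step 5), runs together with saponification of the acetate, while the unactivated 1,1-disubstituted alkene is inert to the nucleophilic oxidant.

Step 4
Reactants: 4 epoxy keto alcohol
Product: 5 tert-butyldimethylsilyl (TBS) ether of 4
Conditions: TBSCl, imidazole, DMF, 0 °C → rt
Reagents that add atoms: tert-butyldimethylsilyl chloride, CC(C)(C)[Si](C)(C)Cl
Why: Standard silylation of the only hydroxyl group gives the C16 silyl ether that is carried to step 27.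

Step 5
Reactants: 5 TBS-protected epoxy ketone
Product: 7 (3S)-3-[3-(tert-butyldimethylsilyloxy)prop-1-en-2-yl]hept-5-ynal (C13 aldehyde and C3≡C4 methyl alkyne), via epoxy tosylhydrazone 6 (not isolated)
Conditions: TsNHNH2, AcOH/CH2Cl2 (1:1), −20 °C → rt
Reagents that add atoms: none
Why: Eschenmoser–Tanabe fragmentation, in which the tosylhydrazone opens the epoxide and the resulting alkoxide fragments with loss of N2 and sulfinate, cleaves the former C2–C3 ring bond of carvone into the C13 aldehyde and the C3≡C4 methyl alkyne with the C1 stereocentre as a bystander.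

Step 6
Reactants: 7 alkynal; 8 ethyl 2-(triphenylphosphoranylidene)propanoate
Product: 9 ethyl (12E)-enoate (C11 ester, C12=C13 alkene, C20 methyl)
Conditions: CH2Cl2, rt → 40 °C
Reagents that add atoms: none
Why: Wittig olefination with a stabilised α-methyl ylide gives the E-trisubstituted enoate and brings in C11, C12 and C20.

Step 7
Reactants: 9 E-enoate
Product: 10 (12E)-allylic alcohol (C11 hydroxyl)
Conditions: i-Bu2AlH, CH2Cl2, −78 °C; aq. potassium sodium tartrate
Reagents that add atoms: none
Why: 1,2-Reduction of the enoate by i-Bu2AlH stops at the allylic alcohol and leaves the alkyne, the silyl ether and the 1,1-disubstituted alkene alone.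

Step 8
Reactants: 10 E-allylic alcohol
Product: 11 (12S,13S)-12,13-epoxy-11-ol
Conditions: Ti(OiPr)4 (cat.), L-(+)-diethyl tartrate (cat.), t-BuOOH, 4 Å MS, CH2Cl2, −20 °C
Reagents that add atoms: tert-butyl hydroperoxide, CC(C)(C)OO
Why: Sharpless asymmetric epoxidation, in which L-(+)-diethyl tartrate delivers oxygen to the face of the E-2-methyl allylic alcohol that gives the (12S,13S)-epoxide, sets the C12–O bond of the future lactone by reagent control and touches no alkene that lacks a free allylic hydroxyl.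

Step 9
Reactants: 11 epoxy alcohol
Product: 12 (12R)-11,12-diol
Conditions: LiAlH4, THF, 0 °C → rt
Reagents that add atoms: none
Why: SN2 hydride opening of the 2,3-epoxy alcohol at the less substituted C13 gives the 1,2-diol, so the C12–O bond and its spatial arrangement are retained (the descriptor becomes 12R only through a change of priorities).

Step 10
Reactants: 12 diol
Product: 13 11,12-bis(triethylsilyl) (TES) ether
Conditions: TESOTf, 2,6-lutidine, CH2Cl2, −78 → 0 °C
Reagents that add atoms: triethylsilyl triflate, CC[Si](CC)(CC)OS(=O)(=O)C(F)(F)F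
Why: A silyl triflate with a hindered base silylates both the primary and the tertiary hydroxyl, the triethylsilyl pair being chosen so that the primary one can be singled out in step 14.

Step 11
Reactants: 13 bis-TES alkyne
Product: 15 (3E)-4-iodoalkene, via alkenylzirconocene chloride 14 (not isolated)
Conditions: Cp2Zr(H)Cl, THF, rt → 40 °C; then I2, THF, −20 °C
Reagents that add atoms: iodine, II
Why: In this hydrozirconation–iodination, syn addition of Zr–H places zirconium on C4, next to the small methyl and away from the β-branched C2–C1 side (a slight excess of reagent equilibrates the regioisomers), iodinolysis with retention gives the E-iodoalkene, and the alkyne reacts far faster than the 1,1-disubstituted alkene.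

Step 12
Reactants: 16 4-methoxybenzyl alcohol; 17 allyl bromide
Product: 18 allyl 4-methoxybenzyl (PMB) ether
Conditions: NaH, THF/DMF, 0 °C → rt
Reagents that add atoms: none
Why: Williamson ether synthesis of a primary alkoxide with an allylic bromide.

Step 13
Reactants: 15 (3E)-4-iodoalkene; 18 allyl PMB ether
Product: 20 (3E)-trisubstituted alkene carrying C5–C7 and the C7 PMB ether, via alkyl-9-BBN 19 (not isolated)
Conditions: 18, 9-BBN-H, THF, 0 °C → rt; then 15, Pd(dppf)Cl2 (cat.), AsPh3 (cat.), Cs2CO3, DMF/THF/H2O, rt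
Reagents that add atoms: none
Why: In this B-alkyl Suzuki–Miyaura coupling, anti-Markovnikov hydroboration of the allyl ether gives a primary alkylborane that couples with the alkenyl iodide with retention to give the E-C3=C4 alkene, and the coupling is placed here so that no second iodoalkene is present when palladium is used.

Step 14
Reactants: 20 bis-TES ether
Product: 21 (12R)-C11 aldehyde with the C12 TES ether retained
Conditions: (COCl)2, DMSO, CH2Cl2, −78 → −40 °C; Et3N, −78 → 0 °C
Reagents that add atoms: none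
Why: Swern oxidation applied directly to the silyl ether works because the activated sulfoxide attacks only the unhindered primary TES ether, so the C11 aldehyde is unveiled in one operation while the tertiary TES, the TBS and the PMB ethers stay.

Step 15
Reactants: 21 aldehyde
Product: 22 (11S,12R)-10,11-epoxide
Conditions: Me3SI, n-BuLi, THF, −10 °C → rt
Reagents that add atoms: trimethylsulfonium iodide, C[S+](C)C.[I-]
Why: Corey–Chaykovsky methylene transfer to the non-enolisable aldehyde adds C10, with polar Felkin–Anh attack anti to the C12–O bond favouring the (11S)-epoxide, a centre that is erased in step 28.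

Step 16
Reactants: 22 terminal epoxide; 23 propyne
Product: 25 (11S,12R)-homopropargylic alcohol (C9≡C8–C19), via 1-propynyllithium 24 (not isolated)
Conditions: 23, n-BuLi, THF, −78 °C; BF3·OEt2; then 22, −78 °C
Reagents that add atoms: none
Why: BF3-assisted alkynylation of the terminal epoxide at its unhindered CH2 (C10) by the lithium acetylide adds C8, C9 and C19, and the minor C11 epimer is removed by chromatography at this alcohol.

Step 17
Reactants: 25 homopropargylic alcohol
Product: 26 C11 TBS ether
Conditions: TBSOTf, 2,6-lutidine, CH2Cl2, 0 °C → rt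
Reagents that add atoms: tert-butyldimethylsilyl triflate, CC(C)(C)[Si](C)(C)OS(=O)(=O)C(F)(F)F
Why: The silyl triflate overcomes the hindrance of the neopentyl-type secondary hydroxyl and masks C11 until the hydride step is over.

Step 18
Reactants: 26 methyl alkyne
Product: 28 (8E)-8-iodoalkene, via alkenylzirconocene chloride 27 (not isolated)
Conditions: Cp2Zr(H)Cl, THF, rt → 40 °C; then I2, THF, −20 °C
Reagents that add atoms: iodine, II
Why: In this hydrozirconation–iodination, syn Zr–H addition puts zirconium on the methyl-bearing C8, far from the bulky C11/C12 silyloxy carbons, and iodinolysis with retention gives the E-2-iodoalkene, while the tri- and 1,1-disubstituted alkenes are too slow to compete.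

Step 19
Reactants: 28 iodo diene
Product: 29 (3S,4S)-3,4-epoxide
Conditions: 1,2:4,5-di-O-isopropylidene-β-L-erythro-2,3-hexodiulo-2,6-pyranose (L-fructose-derived Shi ketone, 30 mol%), KHSO5 (as 2KHSO5·KHSO4·K2SO4), K2CO3, n-Bu4NHSO4 (cat.), MeCN/CH2(OMe)2, aq. Na2B4O7 buffer (pH 10.5), 0 °C
Reagents that add atoms: potassium peroxymonosulfate, [K+].[O-]S(=O)(=O)OO
Why: In this Shi epoxidation the chiral dioxirane reacts through its spiro transition state with the only electron-rich trialkyl alkene (the iodoalkene and the allylic-oxygenated 1,1-disubstituted alkene are deactivated), and the L-series ketone is the enantiomer that gives the (S,S)-epoxide and so sets C3 and C4 by reagent control.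

Step 20
Reactants: 29 PMB ether
Product: 30 C7 primary alcohol
Conditions: DDQ, CH2Cl2/pH 7 phosphate buffer, 0 °C
Reagents that add atoms: none
Why: Oxidative cleavage of the PMB ether by DDQ through the benzylic oxocarbenium ion under buffered conditions spares the epoxide, the iodoalkene and the silyl ethers.

Step 21
Reactants: 30 primary alcohol
Product: 31 seco epoxy aldehyde vinyl iodide (C7 aldehyde, (3S,4S)-epoxide, (8E)-iodoalkene, 11S, 12R)
Conditions: Dess–Martin periodinane, pyridine, CH2Cl2, 0 °C → rt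
Reagents that add atoms: none
Why: Dess–Martin oxidation under pyridine buffering gives the aldehyde without free acid that could open the epoxide.

Step 22
Reactants: 31 seco epoxy aldehyde vinyl iodide
Product: 33 (7R,8E)-14-membered allylic alcohol retaining the 3,4-epoxide, via alkenylchromium dichloride 32 (not isolated)
Conditions: CrCl2 (excess), NiCl2 (1 mol% of the CrCl2), DMSO/THF, rt, slow addition of 31 (final 2 mM); aq. sodium serinate work-up
Reagents that add atoms: none
Why: CrCl2 reduces NiCl2 to zerovalent nickel, which inserts into the C8–I bond, and transmetalation to trivalent chromium gives alkenylchromium 32 with the E geometry kept, which adds to the C7 aldehyde in a Nozaki–Hiyama–Kishi reaction whose closest precedents are vinyl iodide–aldehyde closures of ten- to sixteen-membered carbocycles. The one ring closed is the 14-membered carbocycle, by exo-trig 1,2-addition of C8 to the C7 carbonyl under syringe-pump dilution, and C7–C8 is the one skeletal bond formed. The new C7 stereocentre has no directing neighbour, so it is set by the cyclising conformer, in which the carbonyl oxygen turns outward to chromium and the C8 methyl stays clear of the C5–C6 chain; the (7R) outcome is a prediction and the least secure point of the route. The selectivity needed is addition to the aldehyde alone, and the low basicity and modest nucleophilicity of the alkenylchromium secure this for the trisubstituted epoxide, the three silyl ethers and the 1,1-disubstituted alkene. Placing the bond opposite C1 and C12 keeps the bulky silyloxy carbons away from the reacting ends. Any chromium alkoxide that goes on to attack C4 only anticipates step 23.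

Step 23
Reactants: 33 macrocyclic epoxy allylic alcohol
Product: 34 (3S,4R,7R)-4,7-epoxy-bridged macrocycle with free C3 hydroxyl
Conditions: camphor-10-sulfonic acid (5 mol%), CH2Cl2, −20 → 0 °C
Reagents that add atoms: none
Why: Acid-catalysed 5-exo-tet opening of the trisubstituted epoxide by the C7 hydroxyl at the tertiary C4, where ring-size and electronic preferences agree, proceeds with inversion to give (4R) and a tetrahydrofuran whose C3 and C8 arms are trans, and it frees the (3S)-hydroxyl with its C–O bond intact.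

Step 24
Reactants: 34 tetrahydrofuran alkene
Product: 35 (8R,9S)-8,9-epoxide
Conditions: L-fructose-derived Shi ketone (as in step 19, 30 mol%), KHSO5 (as 2KHSO5·KHSO4·K2SO4), K2CO3, n-Bu4NHSO4 (cat.), MeCN/CH2(OMe)2, aq. Na2B4O7 buffer (pH 10.5), 0 °C
Reagents that add atoms: potassium peroxymonosulfate, [K+].[O-]S(=O)(=O)OO
Why: Shi epoxidation with the same L-series ketone attacks the only trisubstituted alkene on the same facial sense as in step 19 to give the (8R,9S)-epoxide, and reagent control is chosen because hydroxyl-directed epoxidation of 33 would follow A1,2 strain to the erythro, 8-epi series.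

Step 25
Reactants: 35 epoxide
Product: 36 (3S,8R)-3,8-diol
Conditions: LiEt3BH, THF, 0 → 40 °C
Reagents that add atoms: none
Why: SN2 opening of the trisubstituted epoxide by the strongly nucleophilic hydride LiEt3BH occurs at the secondary C9 and leaves the C8–O bond, which gives the (8R) tertiary alcohol while the silyl ethers are inert.

Step 26
Reactants: 36 diol
Product: 37 3-acetate
Conditions: Ac2O, pyridine, DMAP (cat.), CH2Cl2, 0 °C → rt
Reagents that add atoms: acetic anhydride, CC(=O)OC(C)=O
Why: DMAP-catalysed acetylation distinguishes the secondary C3 hydroxyl from the tertiary C8 hydroxyl on steric grounds.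

Step 27
Reactants: 37 tris-silyl ether
Product: 38 8,11,12,16-tetraol 3-acetate
Conditions: HF·pyridine, pyridine/THF, 0 °C → rt
Reagents that add atoms: none
Why: Fluoride-driven cleavage removes all three silyl ethers under mildly acidic conditions that cause neither migration nor hydrolysis of the acetate.

Step 28
Reactants: 38 tetraol
Product: 39 11-keto 16-enal
Conditions: IBX, DMSO, rt
Reagents that add atoms: none
Why: IBX oxidises the primary allylic alcohol to the enal and the secondary C11 alcohol to the ketone, takes 1,2-diols to α-ketols without C–C cleavage, and cannot touch the two tertiary alcohols.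

Step 29
Reactants: 39 keto enal
Product: 40 11-keto 16-carboxylic acid
Conditions: NaClO2, NaH2PO4, 2-methylbut-2-ene, t-BuOH/H2O, 0 °C → rt
Reagents that add atoms: sodium chlorite, [Na+].[O-]Cl=O
Why: Pinnick oxidation converts the enal to the acrylic acid, with 2-methylbut-2-ene trapping HOCl, and leaves ketone, acetate and tertiary alcohols untouched.

Step 30
Reactants: 40 hydroxy keto acid
Product: 42 CNP0198878.1 (1R,3S,4R,7R,8R,12R), via mixed anhydride 41 (not isolated)
Conditions: 2,4,6-trichlorobenzoyl chloride, Et3N, THF, rt; then slow addition to DMAP, toluene (1 mM), 60 °C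
Reagents that add atoms: none
Why: In this Yamaguchi lactonisation DMAP converts the mixed anhydride into an acylpyridinium ion that the C12 hydroxyl captures in a seven-membered closure, favoured over the ten- or eleven-membered closures through the C8 hydroxyl, with retention at C12 because only the O–H bond is broken.

## Compound list

1 | (R)-(−)-carvone | CC1=CC[C@H](CC1=O)C(C)=C | starting material
2 | (R)-10-chlorocarvone | CC1=CC[C@H](CC1=O)C(=C)CCl | intermediate
3 | (R)-10-acetoxycarvone | CC1=CC[C@H](CC1=O)C(=C)COC(C)=O | intermediate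
4 | (1R,4R,6R)-4-(3-hydroxyprop-1-en-2-yl)-1-methyl-7-oxabicyclo[4.1.0]heptan-2-one | C[C@@]12O[C@@H]1C[C@H](CC2=O)C(=C)CO | intermediate
5 | TBS ether of 4 | C[C@@]12O[C@@H]1C[C@H](CC2=O)C(=C)CO[Si](C)(C)C(C)(C)C | intermediate
6 | epoxy tosylhydrazone of 5 | C[C@@]12O[C@@H]1C[C@H](CC2=NNS(=O)(=O)c1ccc(C)cc1)C(=C)CO[Si](C)(C)C(C)(C)C | intermediate
7 | (3S)-3-[3-(TBS-oxy)prop-1-en-2-yl]hept-5-ynal | C=C(CO[Si](C)(C)C(C)(C)C)[C@H](CC=O)CC#CC | intermediate
8 | ethyl 2-(triphenylphosphoranylidene)propanoate | CCOC(=O)C(C)=P(c1ccccc1)(c1ccccc1)c1ccccc1 | starting material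
9 | ethyl (12E)-enoate | C=C(CO[Si](C)(C)C(C)(C)C)[C@H](C/C=C(\C)C(=O)OCC)CC#CC | intermediate
10 | (12E)-allylic alcohol | C=C(CO[Si](C)(C)C(C)(C)C)[C@H](C/C=C(\C)CO)CC#CC | intermediate
11 | (12S,13S)-epoxy alcohol | C=C(CO[Si](C)(C)C(C)(C)C)[C@H](C[C@@H]1O[C@@]1(C)CO)CC#CC | intermediate
12 | (12R)-11,12-diol | C=C(CO[Si](C)(C)C(C)(C)C)[C@H](CC[C@@](C)(O)CO)CC#CC | intermediate
13 | 11,12-bis-TES ether | C=C(CO[Si](C)(C)C(C)(C)C)[C@H](CC[C@@](C)(O[Si](CC)(CC)CC)CO[Si](CC)(CC)CC)CC#CC | intermediate
14 | C4 alkenylzirconocene chloride | C=C(CO[Si](C)(C)C(C)(C)C)[C@H](CC[C@@](C)(O[Si](CC)(CC)CC)CO[Si](CC)(CC)CC)C/C=C(\C)[Zr](Cl)(C1C=CC=C1)C1C=CC=C1 | intermediate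
15 | (3E)-4-iodoalkene | C=C(CO[Si](C)(C)C(C)(C)C)[C@H](CC[C@@](C)(O[Si](CC)(CC)CC)CO[Si](CC)(CC)CC)C/C=C(\C)I | intermediate
16 | 4-methoxybenzyl alcohol | COc1ccc(CO)cc1 | starting material
17 | allyl bromide | C=CCBr | starting material
18 | allyl 4-methoxybenzyl ether | C=CCOCc1ccc(OC)cc1 | intermediate
19 | B-[3-(4-methoxybenzyloxy)propyl]-9-BBN | COc1ccc(COCCCB2C3CCCC2CCC3)cc1 | intermediate
20 | (3E)-alkene with C7 PMB ether | C=C(CO[Si](C)(C)C(C)(C)C)[C@H](CC[C@@](C)(O[Si](CC)(CC)CC)CO[Si](CC)(CC)CC)C/C=C(\C)CCCOCc1ccc(OC)cc1 | intermediate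
21 | C11 aldehyde | C=C(CO[Si](C)(C)C(C)(C)C)[C@H](CC[C@@](C)(O[Si](CC)(CC)CC)C=O)C/C=C(\C)CCCOCc1ccc(OC)cc1 | intermediate
22 | (11S,12R)-10,11-epoxide | C=C(CO[Si](C)(C)C(C)(C)C)[C@H](CC[C@@](C)(O[Si](CC)(CC)CC)[C@@H]1CO1)C/C=C(\C)CCCOCc1ccc(OC)cc1 | intermediate
23 | propyne | CC#C | starting material
24 | 1-propynyllithium | [Li]C#CC | intermediate
25 | (11S,12R)-homopropargylic alcohol | C=C(CO[Si](C)(C)C(C)(C)C)[C@H](CC[C@@](C)(O[Si](CC)(CC)CC)[C@@H](O)CC#CC)C/C=C(\C)CCCOCc1ccc(OC)cc1 | intermediate
26 | C11 TBS ether | C=C(CO[Si](C)(C)C(C)(C)C)[C@H](CC[C@@](C)(O[Si](CC)(CC)CC)[C@@H](O[Si](C)(C)C(C)(C)C)CC#CC)C/C=C(\C)CCCOCc1ccc(OC)cc1 | intermediate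
27 | C8 alkenylzirconocene chloride | C=C(CO[Si](C)(C)C(C)(C)C)[C@H](CC[C@@](C)(O[Si](CC)(CC)CC)[C@@H](O[Si](C)(C)C(C)(C)C)C/C=C(\C)[Zr](Cl)(C1C=CC=C1)C1C=CC=C1)C/C=C(\C)CCCOCc1ccc(OC)cc1 | intermediate
28 | (8E)-8-iodoalkene | C=C(CO[Si](C)(C)C(C)(C)C)[C@H](CC[C@@](C)(O[Si](CC)(CC)CC)[C@@H](O[Si](C)(C)C(C)(C)C)C/C=C(\C)I)C/C=C(\C)CCCOCc1ccc(OC)cc1 | intermediate
29 | (3S,4S)-epoxide | C=C(CO[Si](C)(C)C(C)(C)C)[C@H](CC[C@@](C)(O[Si](CC)(CC)CC)[C@@H](O[Si](C)(C)C(C)(C)C)C/C=C(\C)I)C[C@@H]1O[C@@]1(C)CCCOCc1ccc(OC)cc1 | intermediate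
30 | C7 primary alcohol | C=C(CO[Si](C)(C)C(C)(C)C)[C@H](CC[C@@](C)(O[Si](CC)(CC)CC)[C@@H](O[Si](C)(C)C(C)(C)C)C/C=C(\C)I)C[C@@H]1O[C@@]1(C)CCCO | intermediate
31 | seco epoxy aldehyde vinyl iodide | C=C(CO[Si](C)(C)C(C)(C)C)[C@H](CC[C@@](C)(O[Si](CC)(CC)CC)[C@@H](O[Si](C)(C)C(C)(C)C)C/C=C(\C)I)C[C@@H]1O[C@@]1(C)CCC=O | intermediate
32 | C8 alkenylchromium dichloride | C=C(CO[Si](C)(C)C(C)(C)C)[C@H](CC[C@@](C)(O[Si](CC)(CC)CC)[C@@H](O[Si](C)(C)C(C)(C)C)C/C=C(\C)[Cr](Cl)Cl)C[C@@H]1O[C@@]1(C)CCC=O | intermediate
33 | (7R,8E)-14-membered allylic alcohol with 3,4-epoxide | C=C(CO[Si](C)(C)C(C)(C)C)[C@H]1C[C@@H]2O[C@@]2(C)CC[C@@H](O)/C(C)=C/C[C@H](O[Si](C)(C)C(C)(C)C)[C@](C)(O[Si](CC)(CC)CC)CC1 | intermediate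
34 | (3S,4R,7R)-tetrahydrofuran alcohol | C=C(CO[Si](C)(C)C(C)(C)C)[C@H]1C[C@H](O)[C@@]2(C)CC[C@@H](O2)/C(C)=C/C[C@H](O[Si](C)(C)C(C)(C)C)[C@](C)(O[Si](CC)(CC)CC)CC1 | intermediate
35 | (8R,9S)-8,9-epoxide | C=C(CO[Si](C)(C)C(C)(C)C)[C@H]1C[C@H](O)[C@@]2(C)CC[C@@H](O2)[C@]3(C)O[C@H]3C[C@H](O[Si](C)(C)C(C)(C)C)[C@](C)(O[Si](CC)(CC)CC)CC1 | intermediate
36 | (3S,8R)-3,8-diol | C=C(CO[Si](C)(C)C(C)(C)C)[C@H]1C[C@H](O)[C@@]2(C)CC[C@@H](O2)[C@](C)(O)CC[C@H](O[Si](C)(C)C(C)(C)C)[C@](C)(O[Si](CC)(CC)CC)CC1 | intermediate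
37 | 3-acetate | C=C(CO[Si](C)(C)C(C)(C)C)[C@H]1C[C@H](OC(C)=O)[C@@]2(C)CC[C@@H](O2)[C@](C)(O)CC[C@H](O[Si](C)(C)C(C)(C)C)[C@](C)(O[Si](CC)(CC)CC)CC1 | intermediate
38 | 8,11,12,16-tetraol 3-acetate | C=C(CO)[C@H]1C[C@H](OC(C)=O)[C@@]2(C)CC[C@@H](O2)[C@](C)(O)CC[C@H](O)[C@](C)(O)CC1 | intermediate
39 | 11-keto 16-enal | C=C(C=O)[C@H]1C[C@H](OC(C)=O)[C@@]2(C)CC[C@@H](O2)[C@](C)(O)CCC(=O)[C@](C)(O)CC1 | intermediate
40 | 11-keto 16-acid | C=C(C(=O)O)[C@H]1C[C@H](OC(C)=O)[C@@]2(C)CC[C@@H](O2)[C@](C)(O)CCC(=O)[C@](C)(O)CC1 | intermediate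
41 | 2,4,6-trichlorobenzoic mixed anhydride of 40 | C=C(C(=O)OC(=O)c3c(Cl)cc(Cl)cc3Cl)[C@H]1C[C@H](OC(C)=O)[C@@]2(C)CC[C@@H](O2)[C@](C)(O)CCC(=O)[C@](C)(O)CC1 | intermediate
42 | CNP0198878.1 | C=C1C(=O)O[C@]2(C)CC[C@@H]1C[C@H](OC(C)=O)[C@@]1(C)CC[C@@H](O1)[C@](C)(O)CCC2=O | target

## Step count and risks

Total step count: 30.
Longest linear sequence: 29 (steps 1–11 and 13–30, from carvone).

**Step 22.** The two faces of the C7 aldehyde may be attacked with little discrimination during ring closure, because only the ring conformer controls C7. The fallback sets C7 by reduction instead of by C–C bond formation. It sets out from 33, whatever its composition at C7. Dess–Martin oxidation gives the macrocyclic enone F1. Reagent-controlled 1,2-reduction follows, using (S)-2-methyl-CBS-oxazaborolidine and catecholborane at −78 °C, with the α-methyl alkenyl group acting as the large substituent. This should return the (7R) alcohol, and the route is rejoined at 33.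

**Step 24.** The bridged macrocycle may expose only one face of C8=C9, so the peripheral bias could override the catalyst and give poor or reversed facial selectivity. The fallback uses hydroxyl direction and then corrects C7. It sets out from 33 and passes through enone F1.
- Reduction with (R)-2-methyl-CBS-oxazaborolidine and catecholborane gives the (7S)-allylic alcohol F2.
- F2 is the matched partner of Ti(OiPr)4, L-(+)-diisopropyl tartrate and t-BuOOH, and should give the erythro epoxy alcohol F3 with the required 8,9-epoxide sense.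
- Mitsunobu inversion with 4-nitrobenzoic acid gives the (7R)-4-nitrobenzoate F4.
- Methanolysis (K2CO3, MeOH) gives the threo epoxy alcohol F5.
- Catalytic camphor-10-sulfonic acid closes the tetrahydrofuran onto C4, and the route is rejoined at 35.

**Step 30.** Acylation of the hindered tertiary α-ketol hydroxyl may be slow, so that oligomerisation or decay of the activated acrylate takes over. The fallback lactonises before C11 is oxidised and lets the C11 hydroxyl relay the acyl group. It sets out from 38.
- MnO2 oxidises only the primary allylic alcohol, giving the 11-hydroxy enal F6.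
- Pinnick oxidation gives the trihydroxy acid F7.
- Mixed-anhydride lactonisation then has the accessible secondary C11 hydroxyl as nucleophile and gives the eight-membered lactone F8.
- DBU equilibrates F8 with the seven-membered 11-hydroxy lactone F9 by 1,2-acyl shift between the vicinal oxygens.
- Dess–Martin oxidation can act only on the free secondary hydroxyl of F9, so it drains the equilibrium, and the route is rejoined at 42.

Further compounds
F1 | step 22 | macrocyclic C7 enone | C=C(CO[Si](C)(C)C(C)(C)C)[C@H]1C[C@@H]2O[C@@]2(C)CCC(=O)/C(C)=C/C[C@H](O[Si](C)(C)C(C)(C)C)[C@](C)(O[Si](CC)(CC)CC)CC1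
F2 | step 24 | (7S)-allylic alcohol | C=C(CO[Si](C)(C)C(C)(C)C)[C@H]1C[C@@H]2O[C@@]2(C)CC[C@H](O)/C(C)=C/C[C@H](O[Si](C)(C)C(C)(C)C)[C@](C)(O[Si](CC)(CC)CC)CC1
F3 | step 24 | erythro (7S)-8,9-epoxy alcohol | C=C(CO[Si](C)(C)C(C)(C)C)[C@H]1C[C@@H]2O[C@@]2(C)CC[C@H](O)[C@]3(C)O[C@H]3C[C@H](O[Si](C)(C)C(C)(C)C)[C@](C)(O[Si](CC)(CC)CC)CC1
F4 | step 24 | (7R)-4-nitrobenzoate | C=C(CO[Si](C)(C)C(C)(C)C)[C@H]1C[C@@H]2O[C@@]2(C)CC[C@@H](OC(=O)c3ccc(cc3)[N+](=O)[O-])[C@]3(C)O[C@H]3C[C@H](O[Si](C)(C)C(C)(C)C)[C@](C)(O[Si](CC)(CC)CC)CC1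
F5 | step 24 | threo (7R)-8,9-epoxy alcohol | C=C(CO[Si](C)(C)C(C)(C)C)[C@H]1C[C@@H]2O[C@@]2(C)CC[C@@H](O)[C@]3(C)O[C@H]3C[C@H](O[Si](C)(C)C(C)(C)C)[C@](C)(O[Si](CC)(CC)CC)CC1
F6 | step 30 | 11-hydroxy enal | C=C(C=O)[C@H]1C[C@H](OC(C)=O)[C@@]2(C)CC[C@@H](O2)[C@](C)(O)CC[C@H](O)[C@](C)(O)CC1
F7 | step 30 | trihydroxy acid | C=C(C(=O)O)[C@H]1C[C@H](OC(C)=O)[C@@]2(C)CC[C@@H](O2)[C@](C)(O)CC[C@H](O)[C@](C)(O)CC1
F8 | step 30 | eight-membered lactone on O11 | C=C1C(=O)O[C@H]2CC[C@@](C)(O)[C@H]3CC[C@@](C)(O3)[C@@H](OC(C)=O)C[C@H]1CC[C@@]2(C)O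
F9 | step 30 | seven-membered 11-hydroxy lactone | C=C1C(=O)O[C@]2(C)CC[C@@H]1C[C@H](OC(C)=O)[C@@]1(C)CC[C@@H](O1)[C@](C)(O)CC[C@@H]2O
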